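**Assumption:** (2E,6E)-farnesyl acetate, 3-(chloromethyl)furan and furan-3-ylmethanol are bought as such; the hand of BINAP in step 3 is taken from the geraniol hydrogenation model and is to be confirmed on the product by Mosher ester analysis (use the (R)-ligand if the sign is opposite).

## Retrosynthetic overview

1. The lactone C5=CH bond is cut last: an α-chiral C20 aldehyde plus a C5-lithiated 2-silyloxyfuran, which acts as a masked acyl anion of a 4-oxobut-2-enoate. Loss of the carbinol oxygen then unveils the Z-enol lactone.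
2. The aldehyde comes from the (S)-2-methyl alcohol, made by hydroxyl-directed asymmetric hydrogenation of an (E)-2-methylallylic alcohol (sets the only stereocentre).
3. That allylic alcohol comes from copper-catalysed coupling of furan-3-ylmethyl Grignard with 12-hydroxyfarnesyl acetate, itself from SeO2 oxidation of farnesyl acetate (both E-trisubstituted alkenes are bought).
4. The silyloxyfuran comes from 3-(hydroxymethyl)furan-2(5H)-one, made from furan-3-ylmethanol by C2 lithiation, borylation and oxidation.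
5. Rings: ring A (3-alkylfuran) is bought intact. Ring B (lactone) is made first by oxidising a second furan, carried as an aromatic 2-silyloxyfuran, and unveiled in the final step.

## Route

**Step 1**
Reactants: 1 (2E,6E)-3,7,11-trimethyldodeca-2,6,10-trien-1-yl acetate (farnesyl acetate)
Product: 2 (2E,6E,10E)-12-hydroxy-3,7,11-trimethyldodeca-2,6,10-trien-1-yl acetate
Conditions: SeO2 (0.3 equiv), t-BuOOH (70% aq., 3 equiv), salicylic acid (0.1 equiv), CH2Cl2, 0 °C → rt
Reagents that add atoms: selenium dioxide, O=[Se]=O (oxygen carrier); tert-butyl hydroperoxide, CC(C)(C)OO (terminal oxygen source)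
Why: Riley allylic oxidation (ene reaction then [2,3]-sigmatropic shift); the terminal trisubstituted alkene is the most electron-rich (the 2,3-alkene is deactivated by the allylic acetate) and the E-methyl group is oxidised, giving the E-allylic alcohol.

**Step 2**
Reactants: 2 (2E,6E,10E)-12-hydroxy-3,7,11-trimethyldodeca-2,6,10-trien-1-yl acetate; 3 3-(chloromethyl)furan
Product: 5 (2E,6E,10E)-13-(furan-3-yl)-2,6,10-trimethyltrideca-2,6,10-trien-1-ol, via (furan-3-ylmethyl)magnesium chloride 4 (not isolated)
Conditions: 3, Mg, THF, 0 °C (gives 4, 3 equiv); then 2, Li2CuCl4 (5 mol %), THF, −30 → 0 °C; aq. NH4Cl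
Reagents that add atoms: none
Why: Copper-catalysed Grignard coupling with an allylic acetate; attack is at the primary carbon (the SN2′ site would give a quaternary centre), so the 2E-alkene is kept, and the first equivalent of 4 is spent on the free hydroxyl.

**Step 3**
Reactants: 5 (2E,6E,10E)-13-(furan-3-yl)-2,6,10-trimethyltrideca-2,6,10-trien-1-ol
Product: 6 (2S,6E,10E)-13-(furan-3-yl)-2,6,10-trimethyltrideca-6,10-dien-1-ol
Conditions: H2 (30 atm), Ru(OAc)2[(S)-BINAP] (1 mol %), MeOH, 20 °C
Reagents that add atoms: none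
Why: Hydroxyl-directed asymmetric hydrogenation (Noyori allylic alcohol hydrogenation); only the alkene next to the chelating OH is reduced, the two isolated trisubstituted alkenes and the furan are left alone, and the ligand hand sets C2 as S.

**Step 4**
Reactants: 6 (2S,6E,10E)-13-(furan-3-yl)-2,6,10-trimethyltrideca-6,10-dien-1-ol
Product: 7 (2S,6E,10E)-13-(furan-3-yl)-2,6,10-trimethyltrideca-6,10-dienal
Conditions: PhI(OAc)2 (1.1 equiv), TEMPO (10 mol %), CH2Cl2, rt; used crude
Reagents that add atoms: none
Why: Oxoammonium (TEMPO) oxidation stops at the aldehyde under non-basic conditions, so the α-stereocentre is not epimerised and the alkenes and furan are untouched.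

**Step 5**
Reactants: 8 furan-3-ylmethanol
Product: 11 3-(hydroxymethyl)furan-2(5H)-one, via dilithiated furanmethanol 9 (not isolated), via furan-2-ylboronate 10 (not isolated)
Conditions: n-BuLi (2.2 equiv), THF, −78 → 0 °C; B(OMe)3, −78 °C → rt; AcOH (3 equiv), 30% H2O2, 0 °C → rt
Reagents that add atoms: hydrogen peroxide, OO
Why: Alkoxide-directed C2 lithiation, borylation and C–B oxidation give the 2-hydroxyfuran, which tautomerises to the conjugated butenolide with the carbonyl next to the hydroxymethyl-bearing carbon.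

**Step 6**
Reactants: 11 3-(hydroxymethyl)furan-2(5H)-one
Product: 12 tri(propan-2-yl){[2-{[tri(propan-2-yl)silyl]oxy}furan-3-yl]methoxy}silane
Conditions: TIPSOTf (2.2 equiv), Et3N (3 equiv), CH2Cl2, 0 °C
Reagents that add atoms: triisopropylsilyl trifluoromethanesulfonate, CC(C)[Si](C(C)C)(C(C)C)OS(=O)(=O)C(F)(F)F
Why: Silylation of the alcohol and soft enolisation with O-silylation of the butenolide (silyl ketene acetal formation) give the aromatic 2-silyloxyfuran; the bulky silyl group is chosen to survive sec-butyllithium.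

**Step 7 (key step)**
Reactants: 7 (2S,6E,10E)-13-(furan-3-yl)-2,6,10-trimethyltrideca-6,10-dienal; 12 tri(propan-2-yl){[2-{[tri(propan-2-yl)silyl]oxy}furan-3-yl]methoxy}silane
Product: 16 (5Z)-5-[(2S,6E,10E)-13-(furan-3-yl)-2,6,10-trimethyltrideca-6,10-dien-1-ylidene]-3-(hydroxymethyl)furan-2(5H)-one, via 5-lithio silyloxyfuran 13 (not isolated), via lithium alkoxide adduct 14 (not isolated), via furfuryl acetate 15 (not isolated)
Conditions: 12 (1.2 equiv), s-BuLi (1.15 equiv), TMEDA, THF, −78 → 0 °C; 7, −78 °C; Ac2O (1.3 equiv), −78 → 0 °C; Bu4NF·3H2O (3.5 equiv), 0 °C; AcOH (3 equiv), rt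
Reagents that add atoms: none
Why: Proposed new method: sec-butyllithium removes the C5–H of 12 (the α-hydrogen of a cyclic silyl ketene acetal) to give 13, a masked acyl anion of a 4-oxobut-2-enoate whose carbanion carbon becomes the ketone-level C5 of the lactone; it adds to the aldehyde carbon of 7 at −78 °C (two normally electrophilic carbons joined, acyloin-type umpolung addition) without enolising the α-stereocentre, acetylation turns the furfuryl oxygen into a leaving group, and fluoride desilylation releases a furanolate that expels acetate (vinylogous E1cB) to give the enol lactone directly, Z because the branched chain avoids allylic strain against C4–H (any minor E isomer is removed by chromatography), with the primary silyl ether cleaved in the same pot; the closest known chemistry is C5-lithiation and alkylation of 2-silyloxyfurans, addition of 5-lithio-2-methoxyfuran to carbonyl compounds followed by acid-induced formation of γ-ylidenebutenolides, and acetylation/elimination of vinylogous aldol adducts.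

## Compound list

1 | (2E,6E)-3,7,11-trimethyldodeca-2,6,10-trien-1-yl acetate | CC(=O)OC/C=C(\C)CC/C=C(\C)CCC=C(C)C | starting material
2 | (2E,6E,10E)-12-hydroxy-3,7,11-trimethyldodeca-2,6,10-trien-1-yl acetate | CC(=O)OC/C=C(\C)CC/C=C(\C)CC/C=C(\C)CO | intermediate
3 | 3-(chloromethyl)furan | ClCc1ccoc1 | starting material
4 | (furan-3-ylmethyl)magnesium chloride | Cl[Mg]Cc1ccoc1 | intermediate
5 | (2E,6E,10E)-13-(furan-3-yl)-2,6,10-trimethyltrideca-2,6,10-trien-1-ol | C/C(=C\CCc1ccoc1)CC/C=C(\C)CC/C=C(\C)CO | intermediate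
6 | (2S,6E,10E)-13-(furan-3-yl)-2,6,10-trimethyltrideca-6,10-dien-1-ol | C/C(=C\CCc1ccoc1)CC/C=C(\C)CCC[C@H](C)CO | intermediate
7 | (2S,6E,10E)-13-(furan-3-yl)-2,6,10-trimethyltrideca-6,10-dienal | C/C(=C\CCc1ccoc1)CC/C=C(\C)CCC[C@H](C)C=O | intermediate
8 | furan-3-ylmethanol | OCc1ccoc1 | starting material
9 | lithium (2-lithiofuran-3-yl)methanolate (dilithiated furanmethanol) | [Li]OCc1ccoc1[Li] | intermediate
10 | dimethyl {3-[(lithiooxy)methyl]furan-2-yl}boronate | COB(OC)c1occc1CO[Li] | intermediate
11 | 3-(hydroxymethyl)furan-2(5H)-one | O=C1OCC=C1CO | intermediate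
12 | tri(propan-2-yl){[2-{[tri(propan-2-yl)silyl]oxy}furan-3-yl]methoxy}silane | CC(C)[Si](C(C)C)(C(C)C)OCc1ccoc1O[Si](C(C)C)(C(C)C)C(C)C | intermediate
13 | 5-lithio derivative of 12 | [Li]c1cc(CO[Si](C(C)C)(C(C)C)C(C)C)c(O[Si](C(C)C)(C(C)C)C(C)C)o1 | intermediate
14 | lithium alkoxide adduct of 13 to 7 (both carbinol epimers, 2S chain) | C/C(=C\CCc1ccoc1)CC/C=C(\C)CCC[C@H](C)C(O[Li])c1cc(CO[Si](C(C)C)(C(C)C)C(C)C)c(O[Si](C(C)C)(C(C)C)C(C)C)o1 | intermediate
15 | acetate of the adduct (furfuryl acetate) | C/C(=C\CCc1ccoc1)CC/C=C(\C)CCC[C@H](C)C(OC(C)=O)c1cc(CO[Si](C(C)C)(C(C)C)C(C)C)c(O[Si](C(C)C)(C(C)C)C(C)C)o1 | intermediate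
16 | (5Z)-5-[(2S,6E,10E)-13-(furan-3-yl)-2,6,10-trimethyltrideca-6,10-dien-1-ylidene]-3-(hydroxymethyl)furan-2(5H)-one | C/C(=C\CCc1ccoc1)CC/C=C(\C)CCC[C@H](C)/C=C1/C=C(CO)C(=O)O1 | target

## Step count and risks

Total step count: 7. Longest linear sequence: 5 steps (1, 2, 3, 4, 7).

**Step 7 (lithiation of 12, addition, one-pot unveiling).** The fallback sets out from 7 and 12 and comes back at 16. Compound 12 is used as a π-nucleophile instead of being lithiated: BF3·OEt2-promoted vinylogous Mukaiyama aldol addition to 7 (CH2Cl2, −78 °C) gives the hydroxy lactone 5-[(2S,6E,10E)-13-(furan-3-yl)-1-hydroxy-2,6,10-trimethyltrideca-6,10-dien-1-yl]-3-({[tri(propan-2-yl)silyl]oxy}methyl)furan-2(5H)-one F1. Mesylation and base-induced elimination (MsCl, Et3N, then DBU) give the silyl-protected lactone (5Z)-5-[(2S,6E,10E)-13-(furan-3-yl)-2,6,10-trimethyltrideca-6,10-dien-1-ylidene]-3-({[tri(propan-2-yl)silyl]oxy}methyl)furan-2(5H)-one F2. HF·pyridine then gives 16.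

**Step 3 (sense and level of induction on a 2-methylallylic alcohol, which is less documented than geraniol-type substrates).** The fallback sets out from 5 and comes back at 6. TEMPO/PhI(OAc)2 in MeCN–water oxidises 5 to (2E,6E,10E)-13-(furan-3-yl)-2,6,10-trimethyltrideca-2,6,10-trienoic acid F3. Carboxylate-directed hydrogenation with Ru(OAc)2[(S)-BINAP], a tiglic-acid-type substrate with well-established induction, gives (2S,6E,10E)-13-(furan-3-yl)-2,6,10-trimethyltrideca-6,10-dienoic acid F4. LiAlH4 reduction then gives 6.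

**Step 5 (one-pot borylation and oxidation of the furan).** The fallback sets out from 8 and comes back at 11. Compound 8 is C2-lithiated as before but quenched with Me3SiCl (acid work-up cleaves the O-silyl group) to give [2-(trimethylsilyl)furan-3-yl]methanol F5. Buffered peracetic acid (AcOOH, NaOAc, CH2Cl2) converts the 2-silylfuran by ipso-oxidation into 11.

## Further compounds

F1 | step 7 | 5-[(2S,6E,10E)-13-(furan-3-yl)-1-hydroxy-2,6,10-trimethyltrideca-6,10-dien-1-yl]-3-({[tri(propan-2-yl)silyl]oxy}methyl)furan-2(5H)-one | C/C(=C\CCc1ccoc1)CC/C=C(\C)CCC[C@H](C)C(O)C1OC(=O)C(CO[Si](C(C)C)(C(C)C)C(C)C)=C1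
F2 | step 7 | (5Z)-5-[(2S,6E,10E)-13-(furan-3-yl)-2,6,10-trimethyltrideca-6,10-dien-1-ylidene]-3-({[tri(propan-2-yl)silyl]oxy}methyl)furan-2(5H)-one | C/C(=C\CCc1ccoc1)CC/C=C(\C)CCC[C@H](C)/C=C1/C=C(CO[Si](C(C)C)(C(C)C)C(C)C)C(=O)O1
F3 | step 3 | (2E,6E,10E)-13-(furan-3-yl)-2,6,10-trimethyltrideca-2,6,10-trienoic acid | C/C(=C\CCc1ccoc1)CC/C=C(\C)CC/C=C(\C)C(=O)O
F4 | step 3 | (2S,6E,10E)-13-(furan-3-yl)-2,6,10-trimethyltrideca-6,10-dienoic acid | C/C(=C\CCc1ccoc1)CC/C=C(\C)CCC[C@H](C)C(=O)O
F5 | step 5 | [2-(trimethylsilyl)furan-3-yl]methanol | C[Si](C)(C)c1occc1CO
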